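The vessel is closed, stirred and held at one temperature, and Sbt goes over to Pdt in it.

| setting | oak | larch | elm |
|---|---|---|---|
| Sbt | 0.300 M | 0.300 M | 0.300 M |
| Pdt |  | 0.150 M |  |
| time |  |  | 8.8 h |

| run | time / h | [Pdt] / M |
|---|---|---|
| oak run | 0.50 | 0.0294 |
| oak run | 1.0 | 0.0646 |
| oak run | 1.5 | 0.0821 |
| oak run | 2.0 | 0.0983 |
| oak run | 2.5 | 0.1096 |
| oak run | 3.0 | 0.1144 |
| oak run | 3.5 | 0.1216 |
| larch run | 0.50 | 0.1700 |
| larch run | 1.0 | 0.2014 |
| larch run | 1.5 | 0.2183 |
| larch run | 2.0 | 0.2292 |
| larch run | 2.5 | 0.2355 |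
| larch run | 3.0 | 0.2315 |
| larch run | 3.5 | 0.2399 |

(readings scatter by 0.002 M)

1. Pdt in the elm run at 8.8 h, as a share of the Sbt charged

- Overall: Sbt -> Pdt.
- Constant volume, constant temperature.

What does the larch run show that the oak run cannot? Larch starts with an extra 0.150 M of Pdt, yet at 3.5 h it stands above oak by 0.118 M, so the extra has shrunk.

How do you put a number on that? Divide the amount lost by the mean excess and by the time, which gives 0.0675 /h; this is the loss constant, the share of standing Pdt that goes per hour.

Isn't the mean crude? The logarithmic form gives 0.0678 /h, so the mean costs nothing visible here.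

Could added Pdt simply brake the making? That is the weak spot. Oak gains 0.0491 M/h up to 2.0 h and 0.0155 M/h afterwards, yet with 0.131 M as the excess at 2.0 h the two stretches give 0.0680 /h and 0.0674 /h. I read that as a loss of Pdt.

What do you commit to for elm? Elm is charged as oak, so I follow oak. Net rise plus loss gives a making rate of 0.0341 M/h at 2.0 h and 0.0197 M/h at 3.0 h, a fade of 0.549 /h. So 0.0273 M is still to come after 3.5 h. Letting old and new Pdt decay gives 35.5 %.

The forecast says 49 %, within 43 % to 55 %, holding that “Elm repeats oak at a later time”.

The simulation gives 33.1 %, which is 2.4 percentage points below my figure.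

    2 Sbt ⇌ Imd + Sbt (9.216 /M/h, 20.05 /M/h)
    Imd → Pdt (1.098 /h)
    Sbt → Q (0.2808 /h)
    Pdt → Z (0.06912 /h)

Elm ends at 33.1 % because Sbt also turns into Q and Pdt into Z. The elm flask run without the conversion of Pdt into Z reaches 53.4 %. The logarithm of the ratio of those shares, divided by the 0.0691 /h of that conversion, gives the Pdt standing in elm at 8.8 h an effective age of 6.92 h, which puts its weighted time of making 1.88 h after the start. Reckoned with the loss constant of 0.0675 /h instead, the effective age in elm comes to 7.09 h.

The readings were computed on assumed constants.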